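**Retrosynthetic overview**
1. Epimedonin J ⇐ cleavage of three MOM ethers ⇐ C2–OAr bond made by addition–elimination of a phenoxide on a 2-(methylsulfonyl)chromone.
2. Sulfonylchromone ⇐ 2-(methylthio)chromone ⇐ 4-hydroxy-2-thiocoumarin ⇐ CS2 annulation of a 2-hydroxyacetophenone. The pyranone is the only ring built; both benzene rings are bought.
3. Acetophenone ⇐ phloroacetophenone by C-prenylation, then bis-MOM protection that leaves free the OH next to the prenyl group (this fixes 8-prenyl).
4. Aryl partner ⇐ 4-(TBSO)phenol by MOM protection and OMOM-directed ortho-lithiation/prenylation; its silyl ether is opened by fluoride in the coupling flask.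

Assumption: the target has no stereocentre and no E/Z-isomeric alkene (both alkenes are prenyl groups), so "single enantiomer" calls for no stereocontrol.
Assumption: where one reagent acts two or three times in one operation (bis-MOM protection, sulfide to sulfone, cleavage of three MOM groups), the partly converted species count as part of that step and are not numbered.

**Route**

Step 1
Reactants: 1 2,4,6-trihydroxyacetophenone; 2 prenyl bromide (1-bromo-3-methylbut-2-ene)
Product: 3 1-[2,4,6-trihydroxy-3-(3-methylbut-2-en-1-yl)phenyl]ethan-1-one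
Conditions: 2 (1.0 equiv), DBU (1.1 equiv), THF, 0 °C → rt
Reagents that add atoms: prenyl bromide 2, CC(C)=CCBr
Why: The phloroglucinol-type ambident phenoxide is alkylated at carbon (C-prenylation, SN2 at the primary allylic carbon), and since the two open ring positions are equivalent, mono-alkylation gives a single regioisomer.

Step 2
Reactants: 3 1-[2,4,6-trihydroxy-3-(3-methylbut-2-en-1-yl)phenyl]ethan-1-one; 4 chloromethyl methyl ether (MOMCl)
Product: 5 1-[2-hydroxy-4,6-bis(methoxymethoxy)-3-(3-methylbut-2-en-1-yl)phenyl]ethan-1-one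
Conditions: MOMCl (2.2 equiv), i-Pr2NEt (2.5 equiv), CH2Cl2, 0 °C → rt
Reagents that add atoms: chloromethyl methyl ether 4, COCCl
Why: Williamson-type MOM etherification takes the unchelated 4-OH first and then the less hindered chelated OH, leaving free the hydrogen-bonded OH flanked by acetyl and prenyl, which is the oxygen that must become O1 next to C8.

Step 3
Reactants: 5 1-[2-hydroxy-4,6-bis(methoxymethoxy)-3-(3-methylbut-2-en-1-yl)phenyl]ethan-1-one; 6 carbon disulfide
Product: 8 4-hydroxy-5,7-bis(methoxymethoxy)-8-(3-methylbut-2-en-1-yl)-2H-chromene-2-thione, via β-keto dithioacid 7 (not isolated)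
Conditions: t-BuOK (3.3 equiv), CS2 (1.5 equiv), THF, 0 °C → rt; then cold 1 M HCl to pH 3
Reagents that add atoms: carbon disulfide 6, S=C=S
Why: Claisen-type thioacylation of the ketone enolate with CS2 gives the β-keto dithioacid, whose phenol closes onto the thiocarbonyl with loss of H2S on acidification (CS2 annulation), forming the pyranone ring.

Step 4
Reactants: 8 4-hydroxy-5,7-bis(methoxymethoxy)-8-(3-methylbut-2-en-1-yl)-2H-chromene-2-thione; 9 iodomethane
Product: 10 5,7-bis(methoxymethoxy)-8-(3-methylbut-2-en-1-yl)-2-(methylsulfanyl)-4H-chromen-4-one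
Conditions: MeI (1.1 equiv), K2CO3, acetone, rt
Reagents that add atoms: iodomethane 9, CI
Why: The soft sulfur of the ambident thiocoumarin anion is methylated in preference to oxygen (SN2 S-alkylation), which locks the 4-chromone tautomer as a vinylogous thioester.

Step 5
Reactants: 10 5,7-bis(methoxymethoxy)-8-(3-methylbut-2-en-1-yl)-2-(methylsulfanyl)-4H-chromen-4-one; 11 hydrogen peroxide
Product: 12 2-(methanesulfonyl)-5,7-bis(methoxymethoxy)-8-(3-methylbut-2-en-1-yl)-4H-chromen-4-one
Conditions: (NH4)6Mo7O24·4H2O (10 mol %), 30% aq. H2O2 (4 equiv), EtOH, 0 °C → rt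
Reagents that add atoms: hydrogen peroxide 11, OO
Why: Molybdate-catalysed peroxide S-oxidation takes the sulfide through the sulfoxide to the sulfone much faster than it epoxidises a trisubstituted alkene, so the prenyl group and the MOM acetals survive.

Step 6
Reactants: 13 4-[(tert-butyldimethylsilyl)oxy]phenol; 4 chloromethyl methyl ether (MOMCl)
Product: 14 tert-butyl[4-(methoxymethoxy)phenoxy]dimethylsilane
Conditions: MOMCl (1.3 equiv), i-Pr2NEt, CH2Cl2, 0 °C → rt
Reagents that add atoms: chloromethyl methyl ether 4, COCCl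
Why: Williamson-type etherification of the free phenol installs the MOM group that serves as both protecting group and ortho-directing group, while the aryl silyl ether is inert to amine base.

Step 7
Reactants: 14 tert-butyl[4-(methoxymethoxy)phenoxy]dimethylsilane; 2 prenyl bromide
Product: 16 tert-butyl[4-(methoxymethoxy)-3-(3-methylbut-2-en-1-yl)phenoxy]dimethylsilane, via aryllithium 15 (not isolated)
Conditions: s-BuLi (1.2 equiv), TMEDA, THF, −78 °C, 1 h; then CuI (10 mol %), 2, −78 °C → rt
Reagents that add atoms: prenyl bromide 2, CC(C)=CCBr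
Why: Directed ortho-metalation places lithium next to OMOM (OTBS is a far weaker director), and copper-catalysed SN2 allylic substitution at the primary carbon of prenyl bromide gives the linear prenyl arene.

Step 8
Reactants: 16 tert-butyl[4-(methoxymethoxy)-3-(3-methylbut-2-en-1-yl)phenoxy]dimethylsilane; 12 2-(methanesulfonyl)-5,7-bis(methoxymethoxy)-8-(3-methylbut-2-en-1-yl)-4H-chromen-4-one
Product: 18 5,7-bis(methoxymethoxy)-2-[4-(methoxymethoxy)-3-(3-methylbut-2-en-1-yl)phenoxy]-8-(3-methylbut-2-en-1-yl)-4H-chromen-4-one, via caesium phenoxide 17 (not isolated)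
Conditions: 16 (1.1 equiv), CsF (2 equiv), dry DMF, rt → 40 °C
Reagents that add atoms: none
Why: Fluoride opens the aryl silyl ether to the phenoxide, which displaces methanesulfinate from C2 of the vinylogous sulfonyl ester by conjugate addition–elimination (SNAr-type), the MOM groups keeping the chromone from forming a deactivating 7-phenoxide.

Step 9
Reactants: 18 5,7-bis(methoxymethoxy)-2-[4-(methoxymethoxy)-3-(3-methylbut-2-en-1-yl)phenoxy]-8-(3-methylbut-2-en-1-yl)-4H-chromen-4-one
Product: 19 Epimedonin J
Conditions: 3 M aq. HCl/MeOH (1:4), 40 °C, monitored and stopped at full conversion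
Reagents that add atoms: none
Why: Acid-catalysed acetal exchange of the three MOM ethers with methanol frees the phenols under conditions mild enough to spare the ortho-prenylphenols (no chroman formation) and the 2-aryloxy enol ether; there is no stereocentre to set or lose.

**Compound list**
1 | 2,4,6-trihydroxyacetophenone | CC(=O)c1c(O)cc(O)cc1O | starting material
2 | prenyl bromide (1-bromo-3-methylbut-2-ene) | CC(C)=CCBr | starting material
3 | 1-[2,4,6-trihydroxy-3-(3-methylbut-2-en-1-yl)phenyl]ethan-1-one | CC(=O)c1c(O)cc(O)c(CC=C(C)C)c1O | intermediate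
4 | chloromethyl methyl ether | COCCl | starting material
5 | 1-[2-hydroxy-4,6-bis(methoxymethoxy)-3-(3-methylbut-2-en-1-yl)phenyl]ethan-1-one | CC(=O)c1c(OCOC)cc(OCOC)c(CC=C(C)C)c1O | intermediate
6 | carbon disulfide | S=C=S | starting material
7 | 3-[2-hydroxy-4,6-bis(methoxymethoxy)-3-(3-methylbut-2-en-1-yl)phenyl]-3-oxopropanedithioic acid (β-keto dithioacid, potassium salt in the flask) | COCOc1cc(OCOC)c(C(=O)CC(=S)S)c(O)c1CC=C(C)C | intermediate
8 | 4-hydroxy-5,7-bis(methoxymethoxy)-8-(3-methylbut-2-en-1-yl)-2H-chromene-2-thione | S=c1cc(O)c2c(OCOC)cc(OCOC)c(CC=C(C)C)c2o1 | intermediate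
9 | iodomethane | CI | starting material
10 | 5,7-bis(methoxymethoxy)-8-(3-methylbut-2-en-1-yl)-2-(methylsulfanyl)-4H-chromen-4-one | CSc1cc(=O)c2c(OCOC)cc(OCOC)c(CC=C(C)C)c2o1 | intermediate
11 | hydrogen peroxide | OO | starting material
12 | 2-(methanesulfonyl)-5,7-bis(methoxymethoxy)-8-(3-methylbut-2-en-1-yl)-4H-chromen-4-one | CS(=O)(=O)c1cc(=O)c2c(OCOC)cc(OCOC)c(CC=C(C)C)c2o1 | intermediate
13 | 4-[(tert-butyldimethylsilyl)oxy]phenol | CC(C)(C)[Si](C)(C)Oc1ccc(O)cc1 | starting material
14 | tert-butyl[4-(methoxymethoxy)phenoxy]dimethylsilane | COCOc1ccc(O[Si](C)(C)C(C)(C)C)cc1 | intermediate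
15 | {5-[(tert-butyldimethylsilyl)oxy]-2-(methoxymethoxy)phenyl}lithium (aryllithium) | [Li]c1cc(O[Si](C)(C)C(C)(C)C)ccc1OCOC | intermediate
16 | tert-butyl[4-(methoxymethoxy)-3-(3-methylbut-2-en-1-yl)phenoxy]dimethylsilane | COCOc1ccc(O[Si](C)(C)C(C)(C)C)cc1CC=C(C)C | intermediate
17 | caesium 4-(methoxymethoxy)-3-(3-methylbut-2-en-1-yl)phenoxide | [Cs+].[O-]c1ccc(OCOC)c(CC=C(C)C)c1 | intermediate
18 | 5,7-bis(methoxymethoxy)-2-[4-(methoxymethoxy)-3-(3-methylbut-2-en-1-yl)phenoxy]-8-(3-methylbut-2-en-1-yl)-4H-chromen-4-one | COCOc1ccc(Oc2cc(=O)c3c(OCOC)cc(OCOC)c(CC=C(C)C)c3o2)cc1CC=C(C)C | intermediate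
19 | Epimedonin J, 5,7-dihydroxy-2-[4-hydroxy-3-(3-methylbut-2-en-1-yl)phenoxy]-8-(3-methylbut-2-en-1-yl)-4H-chromen-4-one | CC(C)=CCc1cc(Oc2cc(=O)c3c(O)cc(O)c(CC=C(C)C)c3o2)ccc1O | target

**Count**
Total steps: 9. Longest linear sequence: 7 (steps 1, 2, 3, 4, 5, 8, 9); the aryl branch is steps 6 and 7.

**Steps most likely to fail, with fallbacks**

Step 1 (C-prenylation). O-alkylation and double C-alkylation compete and the yield is usually modest. The fallback sets out from 1 and comes back at 5, bypassing steps 1 and 2; it puts the prenyl group on carbon by a sigmatropic shift instead of an intermolecular C-alkylation. Compound 1 is mono-protected at the unchelated 4-OH (MOMCl 1.05 equiv, i-Pr2NEt, CH2Cl2, 0 °C) to give 1-[2,6-dihydroxy-4-(methoxymethoxy)phenyl]ethan-1-one F1. One of its two equivalent chelated OH groups is O-prenylated (2, K2CO3, acetone, reflux) to give 1-[2-hydroxy-4-(methoxymethoxy)-6-[(3-methylbut-2-en-1-yl)oxy]phenyl]ethan-1-one F2. A Claisen–Cope (para-Claisen) rearrangement (N,N-diethylaniline, 190 °C, or Eu(fod)3 in CHCl3 at 60 °C) carries the prenyl group, by two allylic inversions, to the carbon para to the ether oxygen and gives 1-[2,6-dihydroxy-4-(methoxymethoxy)-3-(3-methylbut-2-en-1-yl)phenyl]ethan-1-one F3. MOMCl (1.1 equiv, i-Pr2NEt) then caps the less hindered chelated OH to give 5.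

Step 8 (fluoride-triggered coupling). Fluoride or adventitious hydroxide may attack the sulfone and hydrolyse it to the 4-hydroxycoumarin before the phenoxide has formed. The fallback sets out from 16 and comes back at 18; it separates unmasking from coupling so that no fluoride meets the sulfone. Compound 16 is desilylated alone (TBAF, THF, 0 °C, NH4Cl work-up) to 4-(methoxymethoxy)-3-(3-methylbut-2-en-1-yl)phenol F4, which is purified. F4 is then joined to 12 as its preformed phenoxide (K2CO3, acetone, rt, or NaH, THF, 0 °C) by the classical addition–elimination to give 18.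

Step 9 (acidic MOM cleavage). Protic acid in methanol could cyclise the ortho-prenylphenols to chromans or exchange the 2-aryloxy group for methoxy. The fallback sets out from 18 and comes back at 19; it replaces protic acidolysis by a trans-silylation followed by neutral hydrolysis. TMSOTf with 2,2′-bipyridyl (MeCN, 0 °C → rt) converts the three aryl MOM ethers into aryl trimethylsilyl ethers in a buffered, non-protic medium. This gives 2-{3-(3-methylbut-2-en-1-yl)-4-[(trimethylsilyl)oxy]phenoxy}-8-(3-methylbut-2-en-1-yl)-5,7-bis[(trimethylsilyl)oxy]-4H-chromen-4-one F5. Stirring F5 with water in THF at rt removes the silyl groups and gives 19.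

**Further compounds**
F1 | step 1 | 1-[2,6-dihydroxy-4-(methoxymethoxy)phenyl]ethan-1-one | CC(=O)c1c(O)cc(OCOC)cc1O
F2 | step 1 | 1-[2-hydroxy-4-(methoxymethoxy)-6-[(3-methylbut-2-en-1-yl)oxy]phenyl]ethan-1-one | CC(=O)c1c(O)cc(OCOC)cc1OCC=C(C)C
F3 | step 1 | 1-[2,6-dihydroxy-4-(methoxymethoxy)-3-(3-methylbut-2-en-1-yl)phenyl]ethan-1-one | CC(=O)c1c(O)cc(OCOC)c(CC=C(C)C)c1O
F4 | step 8 | 4-(methoxymethoxy)-3-(3-methylbut-2-en-1-yl)phenol | COCOc1ccc(O)cc1CC=C(C)C
F5 | step 9 | 2-{3-(3-methylbut-2-en-1-yl)-4-[(trimethylsilyl)oxy]phenoxy}-8-(3-methylbut-2-en-1-yl)-5,7-bis[(trimethylsilyl)oxy]-4H-chromen-4-one | C[Si](C)(C)Oc1ccc(Oc2cc(=O)c3c(O[Si](C)(C)C)cc(O[Si](C)(C)C)c(CC=C(C)C)c3o2)cc1CC=C(C)C
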